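The time of reading is the first setting I would turn on this flask, so I ask how long a target molecule lasts.

| setting | east | north-east | flask |
|---|---|---|---|
| substrate | 0.0087 M | 0.019 M | 0.013 M |
| reagent | 2 equiv | 2 equiv | 2.00 equiv |
| remark | run made earlier | run made earlier |  |
| time |  |  | 8.0 min |

| run | time / min | over-reaction product / % | target / % | substrate / % |
|---|---|---|---|---|
| east | 0.667 | 8.2 | 53.5 | 1.1 |
| east | 2.00 | 36.9 | 51.6 | 0.6 |
| east | 4.00 | 70.0 | 29.6 | 0 |
| east | 6.00 | 82.4 | 13.3 | 0 |
| east | 8.00 | 90.3 | 6.9 | 0 |
| north-east | 1.50 | 22.9 | 53.1 | 2.4 |
| north-east | 3.00 | 50.6 | 38.4 | 0.9 |
| north-east | 5.00 | 72.4 | 20.7 | 1.6 |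
| north-east | 6.00 | 80.4 | 15.8 | 0.6 |
| north-east | 8.00 | 88.5 | 6.9 | 0.7 |

(each reading ± 1 percentage point)

- a reading of substrate is of its free form alone

- ratio of over-reaction product to target at 0.80 s
- ratio of over-reaction product to target at 20 s
- ratio of over-reaction product to target at 8.0 min
- which of over-reaction product and target there is more of at 8.0 min

In the east run the three readings add up to 62.8% at 0.667 min, but to 99.6% at 4.00 min. From that time on I therefore treat a molecule as either target or over-reaction product, with one fork left. Target falls from 29.6% to 6.9% by 8.00 min, which gives 0.364 /min for the loss constant of target, the logarithm of the fall in c(target) divided by the time taken, an apparent first-order rate constant. A target molecule present at 4.00 min is thus still target at 8.00 min with a chance of 0.233.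

Substrate concentration is the next setting. By hand, a loss that followed the charge would grow by a factor of 2.18 from the east run to the north-east run. The north-east readings instead give 0.366 /min, and the ratio at 8.00 min reads 12.8 there against 13.1 in the east run. So for this flask, charged between the two, I commit to 13.0 at 8.0 min, with over-reaction product ahead. That ratio rests on a target reading of 6.9% with a scatter of 1 percentage point.

Reagent is the last setting, but both runs and this flask hold it at 2.00 equiv, so the runs show me nothing about it.

For the early times I take the ratio as the loss constant times the mean age of a target molecule. At 0.80 s target has only begun to form, so I put that mean age at half the time, 0.400 s, which gives 0.00243. Half the time at 20 s, 10.0 s, gives 0.0607, but I hold this as a low figure. In the east run substrate already reads 1.1% at 0.667 min, so formation is not steady over these seconds, and target formed early makes the mean age longer than half the time.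

The forecast gives 0.003, 0.075 and 13, with over-reaction product ahead, on the ground that “the steps behave as first order”. Its early ratios stand above mine.

The flask gives 0.00254, 0.0735 and 12.0, with over-reaction product ahead, 89.9% against 7.47% of target.

    substrate → intermediate A (k = 0.0670 /s)
    substrate → target (k = 0.0300 /s)
    substrate + reagent ⇌ intermediate B (K = 72.0 /M, k = 0.720 /M/s)
    intermediate A → target (k = 0.0280 /s)
    target → over-reaction product (k = 0.00630 /s)
    substrate + intermediate A → side product (k = 0.390 /M/s)

In this flask at 2.49 min, target is made at 0.294 of the rate at which it is used up. With the chance carried over, the 28.8% of target in this flask at 4.00 min becomes 6.71% at 8.00 min, where the flask holds 7.47%. The neighbour charged with 5.00 equiv of reagent holds 9.41% of target at 8.00 min, and the loss constant reads that excess over this flask as a lag of 0.634 min.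

The numbers in the tables were generated by integration with made-up constants; noise was put on by code.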